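Ring B (the cyclohexadienone) is a cyclic β-triketone: its quaternary C-4 (methyl, prenyl) lies between the carbonyl-level carbons C-3 and C-5 (C-1 is the ring C=O, C-2 carries butanoyl, C-6 the CH2 bridge). Everything rests on the C-3–C-4 Claisen bond. A triketide chain, carried as a 4-methoxy-2-pyranone (lactone and enol ether as carbonyl masks), is unfolded by methoxide and refolded in the same operation by Dieckmann closure of its tertiary ketone α-carbon onto the ester, giving the six-membered trione with both C-4 substituents in place. Butanoylation then makes C-4 stereogenic, the enantiomers are separated, and an ortho-quinone methide from ring A adds the methylene bridge.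

Key step: step 3

Remark: β-triketone units are drawn as one tautomer throughout; the descriptor (R) of 10 and 17 belongs to the tautomers drawn; 4, 5 and 9 are racemates. The configuration is not induced in the route but obtained by separation of enantiomers in step 5, and the absolute configuration of the enantiomer taken on has to be assigned experimentally.

Step 1
Reactants: 1 4-methoxy-6-methyl-2H-pyran-2-one; 2 1-bromo-3-methylbut-2-ene (prenyl bromide)
Product: 3 4-methoxy-6-(4-methylpent-3-en-1-yl)-2H-pyran-2-one
Conditions: LiN(i-Pr)2 (1.1 equiv), THF–DMPU, −78 °C; then 2, −78 → −20 °C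
Reagents that add atoms: none
Why: Lateral (vinylogous) deprotonation of the 6-methyl group of the 4-methoxy-2-pyranone gives a delocalized anion that is alkylated at the exocyclic carbon by the allylic bromide (SN2), a known lateral alkylation of this pyranone.

Step 2
Reactants: 3 4-methoxy-6-(4-methylpent-3-en-1-yl)-2H-pyran-2-one
Product: 4 (±)-4-methoxy-6-(5-methylhex-4-en-2-yl)-2H-pyran-2-one
Conditions: LiN(i-Pr)2 (1.1 equiv), THF–DMPU, −78 °C; then MeI, −78 → 0 °C
Reagents that add atoms: iodomethane, CI
Why: A second lateral deprotonation at the CH2 next to the ring and C-methylation of the anion (enolate-type alkylation) should give the branched side chain; the new C–H stereocentre forms as a racemate and is erased in step 3.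

Step 3
Reactants: 4 (±)-4-methoxy-6-(5-methylhex-4-en-2-yl)-2H-pyran-2-one
Product: 7 2-methyl-2-(3-methylbut-2-en-1-yl)cyclohexane-1,3,5-trione, via ring-opened enol-ether ester 5 (not isolated), via cyclized enol-ether enolate 6 (not isolated)
Conditions: NaOMe (3 equiv), MeOH, reflux; then 1 M HCl, THF–H2O, rt
Reagents that add atoms: water, O
Why: Methoxide opens the lactone of 4 at its carbonyl carbon to ester 5 (reversible; O-reclosure only returns 4), and the tertiary α-carbon of the ketone in 5, as its enolate, attacks the ester carbon in an intramolecular Claisen (Dieckmann) condensation, so the net change is an O→C acyl transfer. The closest known reaction types are the alkoxide-induced isomerization of enol lactones to cyclic 1,3-diones and the biomimetic Claisen folding of pyranone-masked polyketide chains into phloroglucinol rings. The six-membered ring closes in the 6-(enolendo)-exo-trig mode, helped by the (E) double bond inherited from the pyranone, which holds the ester and the ketone arm cis. No stereocentre has to be controlled: 6 is formed as a mirror-symmetric enolate and 7 is achiral, so the racemic C–H centre of 4 is simply erased, and the quaternary carbon becomes stereogenic only in step 4. The step needs C- over O-cyclization and condensation over cleavage, and both should be secured thermodynamically, because only the C-cyclized vinylogous acid 6 is deprotonated irreversibly by methoxide, while the enol-ether mask keeps the ester neutral and leaves no second ketone that could divert the chain into an aldol–aromatization. Dilute HCl then hydrolyses the methyl enol ether of 6 to trione 7.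

Step 4
Reactants: 7 2-methyl-2-(3-methylbut-2-en-1-yl)cyclohexane-1,3,5-trione; 8 butanoic acid
Product: 9 (±)-2-butanoyl-3,5-dihydroxy-4-methyl-4-(3-methylbut-2-en-1-yl)cyclohexa-2,5-dien-1-one
Conditions: DCC (1.05 equiv), DMAP (0.3 equiv), CH2Cl2, 0 °C → rt
Reagents that add atoms: none
Why: O-Acylation of the enol of 7 followed by DMAP-mediated O→C acyl transfer (Fries-type rearrangement of enol esters of cyclic 1,3-diones) should give the C-acyl β-triketone; the two nucleophilic ring carbons of 7 are enantiotopic, so the quaternary carbon becomes a stereocentre here and 9 forms as the racemate.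

Step 5
Reactants: 9 (±)-2-butanoyl-3,5-dihydroxy-4-methyl-4-(3-methylbut-2-en-1-yl)cyclohexa-2,5-dien-1-one
Product: 10 (R)-2-butanoyl-3,5-dihydroxy-4-methyl-4-(3-methylbut-2-en-1-yl)cyclohexa-2,5-dien-1-one
Conditions: preparative SFC, amylose tris(3,5-dimethylphenylcarbamate) phase, CO2/MeOH (0.1% HCO2H), 35 °C
Reagents that add atoms: none
Why: Resolution by chromatography on a chiral stationary phase should separate the enantiomers, and the quaternary centre, which has no α-hydrogen, cannot epimerize afterwards.

Step 6
Reactants: 11 benzene-1,3,5-triol (phloroglucinol); 12 hexanoyl chloride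
Product: 13 1-(2,4,6-trihydroxyphenyl)hexan-1-one
Conditions: AlCl3 (3 equiv), PhNO2–CH2Cl2, 0 → 45 °C; then ice/aq. HCl
Reagents that add atoms: none
Why: Friedel–Crafts acylation of the symmetric, strongly activated arene should stop at the mono-ketone because the chelated acylphloroglucinol is deactivated.

Step 7
Reactants: 13 1-(2,4,6-trihydroxyphenyl)hexan-1-one
Product: 14 1-(2,6-dihydroxy-4-methoxyphenyl)hexan-1-one
Conditions: Me2SO4 (1.0 equiv), K2CO3, acetone, rt
Reagents that add atoms: dimethyl sulfate, COS(=O)(=O)OC
Why: The 4-OH, para to the ketone, is the most acidic hydroxyl and the only one not engaged in hydrogen bonding to the carbonyl, so one equivalent of the methylating agent should etherify it selectively (Williamson-type O-methylation).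

Step 8
Reactants: 14 1-(2,6-dihydroxy-4-methoxyphenyl)hexan-1-one
Product: 15 1-{3-[(dimethylamino)methyl]-2,6-dihydroxy-4-methoxyphenyl}hexan-1-one
Conditions: 37% aq. CH2O (1.0 equiv), 40% aq. Me2NH (1.0 equiv), EtOH, 0 °C → rt
Reagents that add atoms: formaldehyde, C=O; dimethylamine, CNC
Why: Phenolic Mannich reaction at one of the two equivalent free ring positions ortho to a hydroxyl, held at mono-substitution by stoichiometry.

Step 9
Reactants: 10 (R)-2-butanoyl-3,5-dihydroxy-4-methyl-4-(3-methylbut-2-en-1-yl)cyclohexa-2,5-dien-1-one; 15 1-{3-[(dimethylamino)methyl]-2,6-dihydroxy-4-methoxyphenyl}hexan-1-one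
Product: 17 elaphopilosin B, via ortho-quinone methide 16 (not isolated)
Conditions: 10 (1.0 equiv), 15 (1.2 equiv), 1,4-dioxane, 95 °C, N2
Reagents that add atoms: none
Why: The acidic triketone 10 protonates the amine of 15, thermal loss of dimethylamine gives ortho-quinone methide 16, and Michael addition of the only free nucleophilic ring carbon (C-6) of 10 followed by rearomatization should give the methylene bridge without touching the quaternary stereocentre.

Compound list
1 | 4-methoxy-6-methyl-2H-pyran-2-one | COC1=CC(=O)OC(C)=C1 | starting material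
2 | 1-bromo-3-methylbut-2-ene (prenyl bromide) | CC(C)=CCBr | starting material
3 | 4-methoxy-6-(4-methylpent-3-en-1-yl)-2H-pyran-2-one | COC1=CC(=O)OC(CCC=C(C)C)=C1 | intermediate
4 | (±)-4-methoxy-6-(5-methylhex-4-en-2-yl)-2H-pyran-2-one | COC1=CC(=O)OC(C(C)CC=C(C)C)=C1 | intermediate
5 | methyl (2E)-3-methoxy-6,9-dimethyl-5-oxodeca-2,8-dienoate (racemic, ring-opened enol-ether ester) | COC(=O)/C=C(/OC)CC(=O)C(C)CC=C(C)C | intermediate (not isolated)
6 | 5-methoxy-2-methyl-2-(3-methylbut-2-en-1-yl)cyclohex-4-ene-1,3-dione (present as its symmetric sodium enolate) | COC1=CC(=O)C(C)(CC=C(C)C)C(=O)C1 | intermediate (not isolated)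
7 | 2-methyl-2-(3-methylbut-2-en-1-yl)cyclohexane-1,3,5-trione (achiral, enolized) | CC(C)=CCC1(C)C(=O)CC(=O)CC1=O | intermediate
8 | butanoic acid | CCCC(=O)O | starting material
9 | (±)-2-butanoyl-3,5-dihydroxy-4-methyl-4-(3-methylbut-2-en-1-yl)cyclohexa-2,5-dien-1-one | CCCC(=O)C1=C(O)C(C)(CC=C(C)C)C(O)=CC1=O | intermediate
10 | (R)-2-butanoyl-3,5-dihydroxy-4-methyl-4-(3-methylbut-2-en-1-yl)cyclohexa-2,5-dien-1-one | CCCC(=O)C1=C(O)[C@](C)(CC=C(C)C)C(O)=CC1=O | intermediate
11 | benzene-1,3,5-triol (phloroglucinol) | Oc1cc(O)cc(O)c1 | starting material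
12 | hexanoyl chloride | CCCCCC(=O)Cl | starting material
13 | 1-(2,4,6-trihydroxyphenyl)hexan-1-one | CCCCCC(=O)c1c(O)cc(O)cc1O | intermediate
14 | 1-(2,6-dihydroxy-4-methoxyphenyl)hexan-1-one | CCCCCC(=O)c1c(O)cc(OC)cc1O | intermediate
15 | 1-{3-[(dimethylamino)methyl]-2,6-dihydroxy-4-methoxyphenyl}hexan-1-one | CCCCCC(=O)c1c(O)cc(OC)c(CN(C)C)c1O | intermediate
16 | 2-hexanoyl-3-hydroxy-5-methoxy-6-methylidenecyclohexa-2,4-dien-1-one (ortho-quinone methide) | CCCCCC(=O)C1=C(O)C=C(OC)C(=C)C1=O | intermediate (not isolated)
17 | elaphopilosin B, (4R)-2-butanoyl-6-[(3-hexanoyl-2,4-dihydroxy-6-methoxyphenyl)methyl]-3,5-dihydroxy-4-methyl-4-(3-methylbut-2-en-1-yl)cyclohexa-2,5-dien-1-one | CCCCCC(=O)c1c(O)cc(OC)c(CC2=C(O)[C@@](C)(CC=C(C)C)C(O)=C(C(=O)CCC)C2=O)c1O | target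

Total step count: 9. Longest linear sequence: 6 (steps 1, 2, 3, 4, 5, 9).

Steps most likely to fail

Step 3. The hindered tertiary enolate may fail to add to the ester, so that pyranone 4 and ester 5 only interconvert, or methoxide may add to the pyranone in conjugate fashion and the chain degrades. The fallback sets out from 4 and comes back at 9, bypassing 7 and step 4. It moves the acyl group in first and closes the ring on the unmasked chain held as a magnesium chelate. O-Demethylation of 4 (LiI, 2,4,6-collidine, 130 °C) gives 4-hydroxy-6-(5-methylhex-4-en-2-yl)-2H-pyran-2-one F1. C-3 acylation with butanoic acid 8 (DCC, DMAP, toluene, 60 °C) gives 3-butanoyl-4-hydroxy-6-(5-methylhex-4-en-2-yl)-2H-pyran-2-one F2. Mg(OMe)2 in MeOH at reflux opens the lactone to methyl 2-butanoyl-6,9-dimethyl-3,5-dioxodec-8-enoate F3, whose tertiary α-carbon closes onto the ester in a templated Claisen condensation, giving 9 after acidification.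

Step 9. The ortho-quinone methide 16 may be consumed by self-condensation, or the adduct may form by O-alkylation and cyclodehydrate to a chromene-type product instead of giving the C–C bridge. The fallback sets out from 10 and comes back at 17 with the polarity of the partners reversed. Mannich reaction of 10 (aq. CH2O, Me2NH, EtOH, rt) gives (R)-2-butanoyl-6-[(dimethylamino)methyl]-3,5-dihydroxy-4-methyl-4-(3-methylbut-2-en-1-yl)cyclohexa-2,5-dien-1-one F5. Heated with ketone 14 in dioxane, F5 loses dimethylamine to (S)-2-butanoyl-3-hydroxy-4-methyl-4-(3-methylbut-2-en-1-yl)-6-methylidenecyclohex-2-ene-1,5-dione F6. One of the two equivalent free ring carbons of 14 then adds to F6 in a Friedel–Crafts-type conjugate addition to give 17.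

Step 5. The acidic, tautomerizing β-triketone may tail on the chiral phase so that the enantiomers are not separated cleanly. The fallback sets out from 9 and comes back at 10 through covalent diastereomers. Condensation of 9 with (S)-1-phenylethylamine (EtOH, rt) at the exocyclic butanoyl carbonyl gives two diastereomeric enaminones, separated by crystallization or silica chromatography. The one with the (R)-configured ring, 5-hydroxy-4-methyl-4-(3-methylbut-2-en-1-yl)-2-{1-[((S)-1-phenylethyl)amino]butylidene}cyclohex-5-ene-1,3-dione F4, is hydrolysed (2 M HCl, THF, rt) to 10.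

Further compounds
F1 | step 3 | (±)-4-hydroxy-6-(5-methylhex-4-en-2-yl)-2H-pyran-2-one | CC(C)=CCC(C)C1=CC(O)=CC(=O)O1
F2 | step 3 | (±)-3-butanoyl-4-hydroxy-6-(5-methylhex-4-en-2-yl)-2H-pyran-2-one | CCCC(=O)C1=C(O)C=C(C(C)CC=C(C)C)OC1=O
F3 | step 3 | methyl 2-butanoyl-6,9-dimethyl-3,5-dioxodec-8-enoate (in the flask as its magnesium chelate) | COC(=O)C(C(=O)CCC)C(=O)CC(=O)C(C)CC=C(C)C
F4 | step 5 | 5-hydroxy-4-methyl-4-(3-methylbut-2-en-1-yl)-2-{1-[((S)-1-phenylethyl)amino]butylidene}cyclohex-5-ene-1,3-dione, (R)-configured ring | CCCC(N[C@@H](C)c1ccccc1)=C1C(=O)C=C(O)[C@@](C)(CC=C(C)C)C1=O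
F5 | step 9 | (R)-2-butanoyl-6-[(dimethylamino)methyl]-3,5-dihydroxy-4-methyl-4-(3-methylbut-2-en-1-yl)cyclohexa-2,5-dien-1-one | CCCC(=O)C1=C(O)[C@](C)(CC=C(C)C)C(O)=C(CN(C)C)C1=O
F6 | step 9 | (S)-2-butanoyl-3-hydroxy-4-methyl-4-(3-methylbut-2-en-1-yl)-6-methylidenecyclohex-2-ene-1,5-dione | CCCC(=O)C1=C(O)[C@](C)(CC=C(C)C)C(=O)C(=C)C1=O
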